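**Plan**

- Retrosynthesis (hexahydroazulene locants C1–C8a; ring A five-membered, ring B seven-membered): cut the aryl ester at C4–O, then the C3–isopropyl bond, then C6=C7 of ring B by metathesis. This leaves a 2,3,3-trisubstituted cyclopentanone (ring A).
- Enabling feature: in ring A the oxygenated C3 lies between the CH C3a and the CH2 C2, and the quaternary C8a sits next to C3a. With C3 as a ketone, cutting C2–C3 gives a 4-pentenal (formyl C3, vinyl C1=C2 on C8a). Cutting C3a–C8a of that pentenal gives an allyl vinyl ether whose oxygen (bonded to C3 and C2) ends as the C3 oxygen of the target.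
- Forward: an (E)-vinyl iodide (C3–C6) and (E)-3-methylhexa-2,5-dien-1-ol (C2, C1, C8a, C8, C7) are joined by C–O coupling. A one-flask Claisen rearrangement/hydroacylation builds ring A, metathesis closes ring B, then isopropyl addition, desilylation and acylation follow.
- Stereochemistry: C4 from a Brown methallylboration. C3a/C8a relative configuration from the chair Claisen transition state of two (E)-alkenes, absolute sense from C4 by 1,2-induction. C3 from addition anti to the C8a methyl group of the trans-fused ketone.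

Key step: step 7

Remark: the locants of the hexahydroazulene skeleton of the target are used for the corresponding carbons of all intermediates, open-chain ones included.
Assumption: 3-(trimethylsilyl)prop-2-ynal, pent-1-en-4-yne, 4-acetoxybenzoyl chloride and the reagents named are taken as purchased.

**Route**

Step 1
Reactants: 1 3-(trimethylsilyl)prop-2-ynal
Product: 2 (3S)-5-methyl-1-(trimethylsilyl)hex-5-en-1-yn-3-ol
Conditions: (−)-Ipc2BCl [from (+)-α-pinene], CH2=C(CH3)CH2MgCl, Et2O, −78 °C; then 1, −78 °C; NaOH, H2O2, 0 °C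
Reagents that add atoms: 2-methylallylmagnesium chloride, C=C(C)C[Mg]Cl, delivered as (−)-B-(2-methylallyl)diisopinocampheylborane made in the flask, C=C(C)CB([C@@H]1C[C@@H]2C[C@H]([C@H]1C)C2(C)C)[C@@H]1C[C@@H]2C[C@H]([C@H]1C)C2(C)C
Why: Brown asymmetric methallylboration through a chair six-membered transition state, in which the isopinocampheyl groups derived from (+)-α-pinene should send the methallyl group to the Si face of the ynal and so set C4 as (S).

Step 2
Reactants: 2 (3S)-5-methyl-1-(trimethylsilyl)hex-5-en-1-yn-3-ol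
Product: 3 tert-butyl(dimethyl){[(3S)-5-methyl-1-(trimethylsilyl)hex-5-en-1-yn-3-yl]oxy}silane
Conditions: TBSCl, imidazole, DMF, 25 °C
Reagents that add atoms: tert-butyldimethylsilyl chloride, CC(C)(C)[Si](C)(C)Cl
Why: Standard silylation of a secondary alcohol, which masks the C4 hydroxyl for the coupling, the rearrangement and the Grignard step without touching the stereocentre.

Step 3
Reactants: 3 tert-butyl(dimethyl){[(3S)-5-methyl-1-(trimethylsilyl)hex-5-en-1-yn-3-yl]oxy}silane
Product: 4 tert-butyl(dimethyl){[(3S)-5-methylhex-5-en-1-yn-3-yl]oxy}silane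
Conditions: K2CO3 (cat.), MeOH, 25 °C
Reagents that add atoms: none
Why: Methanolysis cleaves the C(sp)–Si bond selectively, while the hindered silyl ether is stable to these conditions.

Step 4
Reactants: 4 tert-butyl(dimethyl){[(3S)-5-methylhex-5-en-1-yn-3-yl]oxy}silane
Product: 6 tert-butyl{[(1E,3S)-1-iodo-5-methylhexa-1,5-dien-3-yl]oxy}dimethylsilane, via alkenylzirconocene chloride 5 (not isolated)
Conditions: Cp2Zr(H)Cl, THF, 25 °C; then I2, 0 °C
Reagents that add atoms: iodine, II
Why: Hydrozirconation adds Zr–H syn with zirconium at the terminal alkyne carbon and iodinolysis of the C–Zr bond goes with retention, so the (E)-iodide should result, the 1,1-disubstituted alkene being far slower than the alkyne.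

Step 5
Reactants: 7 pent-1-en-4-yne
Product: 10 (2E)-3-methylhexa-2,5-dien-1-ol, via alkenyldimethylalane 8 (not isolated), via lithium alkenylaluminate 9 (not isolated)
Conditions: Me3Al, Cp2ZrCl2 (20 mol%), CH2Cl2, 0 to 25 °C; then n-BuLi, THF, −78 °C; (CH2O)n, 25 °C; aq. HCl
Reagents that add atoms: trimethylaluminium, C[Al](C)C; paraformaldehyde as formaldehyde, C=O
Why: Zirconocene-catalysed Negishi carboalumination adds CH3 and Al syn across the alkyne with CH3 at the internal carbon, and the aluminate is hydroxymethylated with retention, which fixes the (E) geometry (CH3 cis to CH2OH); the alkene is much slower than the alkyne.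

Step 6
Reactants: 6 tert-butyl{[(1E,3S)-1-iodo-5-methylhexa-1,5-dien-3-yl]oxy}dimethylsilane; 10 (2E)-3-methylhexa-2,5-dien-1-ol
Product: 11 tert-butyl(dimethyl){[(1E,3S)-5-methyl-1-{[(2E)-3-methylhexa-2,5-dien-1-yl]oxy}hexa-1,5-dien-3-yl]oxy}silane
Conditions: CuI (10 mol%), 3,4,7,8-tetramethyl-1,10-phenanthroline (20 mol%), Cs2CO3, toluene, 80 °C
Reagents that add atoms: none
Why: Copper-catalysed Ullmann-type C–O coupling of a vinyl iodide with an allylic alcohol goes with retention of the (E)-iodide geometry, so both alkene geometries of the allyl vinyl ether are defined, and 80 °C is below the temperature of the rearrangement.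

Step 7
Reactants: 11 tert-butyl(dimethyl){[(1E,3S)-5-methyl-1-{[(2E)-3-methylhexa-2,5-dien-1-yl]oxy}hexa-1,5-dien-3-yl]oxy}silane
Product: 13 (2S,3R)-2-[(1S)-1-{[tert-butyl(dimethyl)silyl]oxy}-3-methylbut-3-en-1-yl]-3-methyl-3-(prop-2-en-1-yl)cyclopentan-1-one, via pentenal 12 (not isolated)
Conditions: ClCH2CH2Cl, base-washed sealed tube, 120 °C; then 25 °C, [Rh(nbd)(dppe)]BF4 (5 mol%, activated with H2)
Reagents that add atoms: none
Why: Heating effects the Claisen rearrangement of the allyl vinyl ether through a chair transition state and forms C3a–C8a; the cationic rhodium diphosphine catalyst then inserts into the formyl C–H bond of 12, adds Rh–H across the vinyl group to a six-membered acyl–alkyl rhodacycle and closes C2–C3 by reductive elimination. The closest known reaction type is the tandem Claisen rearrangement/intramolecular hydroacylation of allyl vinyl ethers to cyclopentanones, run here as two stages in one flask. Ring A closes as a cyclopentanone by bonding the acyl carbon to the terminal alkene carbon (4-pentenal mode, formally 5-endo-trig), helped by the quaternary C8a. The relative configuration of C3a and C8a follows from the chair with the (E)-enol ether (C4 chain equatorial) and the (E)-allyl unit (allyl chain equatorial, methyl axial), which places the C4 chain cis to the methyl group and trans to the allyl group. Their absolute sense should come from the C4 stereocentre, the new bond forming anti to the C5 methylene with the silyloxy group inside; this facial selectivity is the selectivity the step needs most and is its weakest point. Chemoselectivity of the hydroacylation is secured because only the vinyl group lies at the 4,5-position of the aldehyde, while the allyl and methallyl alkenes would need larger rhodacycles.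

Step 8
Reactants: 13 (2S,3R)-2-[(1S)-1-{[tert-butyl(dimethyl)silyl]oxy}-3-methylbut-3-en-1-yl]-3-methyl-3-(prop-2-en-1-yl)cyclopentan-1-one
Product: 14 (3aR,8S,8aS)-8-{[tert-butyl(dimethyl)silyl]oxy}-3a,6-dimethyl-3,3a,4,7,8,8a-hexahydroazulen-1(2H)-one
Conditions: second-generation Grubbs catalyst RuCl2(=CHPh)(PCy3)(H2IMes) (5 mol%), CH2Cl2 (0.005 M), 40 °C
Reagents that add atoms: none
Why: Ring-closing metathesis of the allyl and methallyl groups closes ring B as a seven-membered ring with the trisubstituted C6=C7 alkene, and the trans arrangement of the two chains gives the trans ring fusion without touching a stereocentre.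

Step 9
Reactants: 14 (3aR,8S,8aS)-8-{[tert-butyl(dimethyl)silyl]oxy}-3a,6-dimethyl-3,3a,4,7,8,8a-hexahydroazulen-1(2H)-one
Product: 15 (3R,3aS,4S,8aR)-4-{[tert-butyl(dimethyl)silyl]oxy}-6,8a-dimethyl-3-(propan-2-yl)-1,2,3a,4,5,8-hexahydroazulen-3-ol
Conditions: i-PrMgCl, LaCl3·2LiCl, THF, −20 to 0 °C; aq. NH4Cl
Reagents that add atoms: isopropylmagnesium chloride, CC(C)[Mg]Cl
Why: Lanthanum-mediated Grignard 1,2-addition (enolisation and β-hydride reduction suppressed) should occur on the face opposite the axial C8a methyl group, which stands 1,3 to the carbonyl carbon, placing the isopropyl group cis to H3a and the new hydroxyl cis to the methyl group (3R).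

Step 10
Reactants: 15 (3R,3aS,4S,8aR)-4-{[tert-butyl(dimethyl)silyl]oxy}-6,8a-dimethyl-3-(propan-2-yl)-1,2,3a,4,5,8-hexahydroazulen-3-ol
Product: 16 jaeschkeanadiol, (3R,3aS,4S,8aR)-6,8a-dimethyl-3-(propan-2-yl)-1,2,3a,4,5,8-hexahydroazulene-3,4-diol
Conditions: Bu4NF, THF, 25 to 50 °C
Reagents that add atoms: none
Why: Fluoride cleaves the secondary silyl ether and no stereocentre is involved.

Step 11
Reactants: 16 jaeschkeanadiol; 17 4-acetoxybenzoyl chloride
Product: 19 ferutinine, via O-acetylferutinine 18 (not isolated)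
Conditions: pyridine, DMAP (cat.), CH2Cl2, 25 °C; then pyrrolidine, 25 °C
Reagents that add atoms: none
Why: DMAP-catalysed acylation should take the secondary C4 hydroxyl with retention and leave the hindered tertiary C3 hydroxyl, and pyrrolidine then removes the phenolic acetate by aminolysis far faster than it attacks the alkyl benzoate.

**Compound list**

1 | 3-(trimethylsilyl)prop-2-ynal | C[Si](C)(C)C#CC=O | starting material
2 | (3S)-5-methyl-1-(trimethylsilyl)hex-5-en-1-yn-3-ol | C[Si](C)(C)C#C[C@@H](O)CC(C)=C | intermediate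
3 | tert-butyl(dimethyl){[(3S)-5-methyl-1-(trimethylsilyl)hex-5-en-1-yn-3-yl]oxy}silane | C[Si](C)(C)C#C[C@@H](O[Si](C)(C)C(C)(C)C)CC(C)=C | intermediate
4 | tert-butyl(dimethyl){[(3S)-5-methylhex-5-en-1-yn-3-yl]oxy}silane | C#C[C@@H](O[Si](C)(C)C(C)(C)C)CC(C)=C | intermediate
5 | chlorobis(cyclopentadienyl)[(1E,3S)-3-{[tert-butyl(dimethyl)silyl]oxy}-5-methylhexa-1,5-dien-1-yl]zirconium | Cl[Zr](/C=C/[C@@H](O[Si](C)(C)C(C)(C)C)CC(C)=C)(C1C=CC=C1)C1C=CC=C1 | intermediate
6 | tert-butyl{[(1E,3S)-1-iodo-5-methylhexa-1,5-dien-3-yl]oxy}dimethylsilane | I/C=C/[C@@H](O[Si](C)(C)C(C)(C)C)CC(C)=C | intermediate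
7 | pent-1-en-4-yne | C#CCC=C | starting material
8 | dimethyl[(1E)-2-methylpenta-1,4-dien-1-yl]alane | C[Al](C)/C=C(\C)CC=C | intermediate
9 | lithium butyl(dimethyl)[(1E)-2-methylpenta-1,4-dien-1-yl]aluminate | [Li+].CCCC[Al-](C)(C)/C=C(\C)CC=C | intermediate
10 | (2E)-3-methylhexa-2,5-dien-1-ol | C=CC/C(C)=C/CO | intermediate
11 | tert-butyl(dimethyl){[(1E,3S)-5-methyl-1-{[(2E)-3-methylhexa-2,5-dien-1-yl]oxy}hexa-1,5-dien-3-yl]oxy}silane | C=CC/C(C)=C/CO/C=C/[C@@H](O[Si](C)(C)C(C)(C)C)CC(C)=C | intermediate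
12 | (2S,3S)-2-[(1S)-1-{[tert-butyl(dimethyl)silyl]oxy}-3-methylbut-3-en-1-yl]-3-ethenyl-3-methylhex-5-enal | O=C[C@H]([C@@H](O[Si](C)(C)C(C)(C)C)CC(C)=C)[C@@](C)(CC=C)C=C | intermediate
13 | (2S,3R)-2-[(1S)-1-{[tert-butyl(dimethyl)silyl]oxy}-3-methylbut-3-en-1-yl]-3-methyl-3-(prop-2-en-1-yl)cyclopentan-1-one | O=C1CC[C@](C)(CC=C)[C@H]1[C@@H](O[Si](C)(C)C(C)(C)C)CC(C)=C | intermediate
14 | (3aR,8S,8aS)-8-{[tert-butyl(dimethyl)silyl]oxy}-3a,6-dimethyl-3,3a,4,7,8,8a-hexahydroazulen-1(2H)-one | CC1=CC[C@@]2(C)CCC(=O)[C@@H]2[C@@H](O[Si](C)(C)C(C)(C)C)C1 | intermediate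
15 | (3R,3aS,4S,8aR)-4-{[tert-butyl(dimethyl)silyl]oxy}-6,8a-dimethyl-3-(propan-2-yl)-1,2,3a,4,5,8-hexahydroazulen-3-ol | CC1=CC[C@@]2(C)CC[C@@](O)(C(C)C)[C@@H]2[C@@H](O[Si](C)(C)C(C)(C)C)C1 | intermediate
16 | jaeschkeanadiol, (3R,3aS,4S,8aR)-6,8a-dimethyl-3-(propan-2-yl)-1,2,3a,4,5,8-hexahydroazulene-3,4-diol | CC1=CC[C@@]2(C)CC[C@@](O)(C(C)C)[C@@H]2[C@@H](O)C1 | intermediate
17 | 4-acetoxybenzoyl chloride | CC(=O)Oc1ccc(cc1)C(Cl)=O | starting material
18 | O-acetylferutinine, [(3R,3aS,4S,8aR)-3-hydroxy-6,8a-dimethyl-3-(propan-2-yl)-1,2,3a,4,5,8-hexahydroazulen-4-yl] 4-acetoxybenzoate | CC1=CC[C@@]2(C)CC[C@@](O)(C(C)C)[C@@H]2[C@@H](OC(=O)c2ccc(OC(C)=O)cc2)C1 | intermediate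
19 | ferutinine, [(3R,3aS,4S,8aR)-3-hydroxy-6,8a-dimethyl-3-(propan-2-yl)-1,2,3a,4,5,8-hexahydroazulen-4-yl] 4-hydroxybenzoate | CC1=CC[C@@]2(C)CC[C@@](O)(C(C)C)[C@@H]2[C@@H](OC(=O)c2ccc(O)cc2)C1 | target

**Step count**

Total step count: 11. Longest linear sequence: 10 steps (steps 1–4 and 6–11).

**Steps most likely to fail**

Most at risk is step 7. The rearrangement may show poor facial selectivity, because the only control over the absolute configuration of C8a (and C3a) is open-chain 1,2-induction from C4, and a wrong C8a cannot be corrected later. The fallback moves the rearrangement to the ester level, where a lithium chelate fixes the C4 oxygen. It sets out from alkyne 4 and alcohol 10. Hydroboration of 4 with disiamylborane and buffered H2O2 oxidation should give (3S)-3-{[tert-butyl(dimethyl)silyl]oxy}-5-methylhex-5-enal F1. NaClO2/NaH2PO4/2-methylbut-2-ene oxidation gives the corresponding acid F2, and DCC/DMAP esterification with 10 gives the (2E)-3-methylhexa-2,5-dien-1-yl ester F3. HF·pyridine frees the β-hydroxy ester F4. Its dianion (LiN(i-Pr)2, 2.2 equiv, THF, −78 to 25 °C) should undergo the chelation-controlled ester enolate Claisen rearrangement, anti to the C5 methylene, to the hydroxy acid F5. TMSCHN2 gives the methyl ester F6, TBSOTf/2,6-lutidine the silyl ether F7, and i-Bu2AlH at −78 °C the aldehyde 12. The route is rejoined at 12, which is cyclised as in the second stage of step 7.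

Next is step 9. The branched Grignard reagent may enolise the ketone or reduce it by β-hydride transfer instead of adding, and the facial selectivity may be eroded. The fallback sets out from ketone 14. Addition of the smaller, non-reducing 2-propenyl nucleophile (CH2=C(CH3)MgBr, CeCl3, THF, −78 °C) should give the isopropenyl carbinol F8, (3S,3aS,4S,8aR)-4-{[tert-butyl(dimethyl)silyl]oxy}-6,8a-dimethyl-3-(prop-1-en-2-yl)-1,2,3a,4,5,8-hexahydroazulen-3-ol. Hydrogenation of its 1,1-disubstituted alkene with RhCl(PPh3)3/H2 (benzene, 25 °C), which spares the trisubstituted ring alkene, rejoins the route at 15.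

Third is step 6. The C–O coupling may be slow at the hindered, base-sensitive vinyl iodide, so that premature rearrangement or decomposition competes. The fallback replaces the halide partner by a boron partner and sets out from alkyne 4 and alcohol 10. Hydroboration of 4 with pinacolborane (Cp2Zr(H)Cl cat.) should give the (E)-vinyl boronate F9. Its oxidative coupling with 10 promoted by Cu(OAc)2 and Et3N at 25 °C under air, with retention of the alkene geometry, rejoins the route at 11.

**Further compounds**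

F1 | step 7 | (3S)-3-{[tert-butyl(dimethyl)silyl]oxy}-5-methylhex-5-enal | O=CC[C@@H](O[Si](C)(C)C(C)(C)C)CC(C)=C
F2 | step 7 | (3S)-3-{[tert-butyl(dimethyl)silyl]oxy}-5-methylhex-5-enoic acid | OC(=O)C[C@@H](O[Si](C)(C)C(C)(C)C)CC(C)=C
F3 | step 7 | (2E)-3-methylhexa-2,5-dien-1-yl (3S)-3-{[tert-butyl(dimethyl)silyl]oxy}-5-methylhex-5-enoate | C=CC/C(C)=C/COC(=O)C[C@@H](O[Si](C)(C)C(C)(C)C)CC(C)=C
F4 | step 7 | (2E)-3-methylhexa-2,5-dien-1-yl (3S)-3-hydroxy-5-methylhex-5-enoate | C=CC/C(C)=C/COC(=O)C[C@@H](O)CC(C)=C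
F5 | step 7 | (2S,3S)-3-ethenyl-2-[(1S)-1-hydroxy-3-methylbut-3-en-1-yl]-3-methylhex-5-enoic acid | OC(=O)[C@H]([C@@H](O)CC(C)=C)[C@@](C)(CC=C)C=C
F6 | step 7 | methyl (2S,3S)-3-ethenyl-2-[(1S)-1-hydroxy-3-methylbut-3-en-1-yl]-3-methylhex-5-enoate | COC(=O)[C@H]([C@@H](O)CC(C)=C)[C@@](C)(CC=C)C=C
F7 | step 7 | methyl (2S,3S)-2-[(1S)-1-{[tert-butyl(dimethyl)silyl]oxy}-3-methylbut-3-en-1-yl]-3-ethenyl-3-methylhex-5-enoate | COC(=O)[C@H]([C@@H](O[Si](C)(C)C(C)(C)C)CC(C)=C)[C@@](C)(CC=C)C=C
F8 | step 9 | (3S,3aS,4S,8aR)-4-{[tert-butyl(dimethyl)silyl]oxy}-6,8a-dimethyl-3-(prop-1-en-2-yl)-1,2,3a,4,5,8-hexahydroazulen-3-ol | CC1=CC[C@@]2(C)CC[C@@](O)(C(C)=C)[C@@H]2[C@@H](O[Si](C)(C)C(C)(C)C)C1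
F9 | step 6 | 2-[(1E,3S)-3-{[tert-butyl(dimethyl)silyl]oxy}-5-methylhexa-1,5-dien-1-yl]-4,4,5,5-tetramethyl-1,3,2-dioxaborolane | CC1(C)OB(/C=C/[C@@H](O[Si](C)(C)C(C)(C)C)CC(C)=C)OC1(C)C
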